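The earlier runs and the new flask come from a simulation with made-up constants, noise included.

I leave the dawn run as written, lean in free catalyst, and add none. The numbers behind that choice follow.

| flask | substrate | free catalyst | time |
|---|---|---|---|
| midnight | 250 mM | 13.0 mM |  |
| winter | 120 mM | 13.0 mM |  |
| noon | 250 mM | 39.0 mM |  |
| dawn | 500 mM | 4.30 mM | 68 min |

- midnight run (time / min: [product] / mM): 2.7: 14.2; 4.7: 22.0; 8.0: 39.6; 14: 68.6; 23: 108.9; 40: 161.9; 68: 216.2
- winter run (time / min: [product] / mM): 2.7: 6.5; 4.7: 9.4; 8.0: 19.9; 14: 31.3; 23: 46.0; 40: 69.1; 68: 92.2
- noon run (time / min: [product] / mM): 2.7: 26.3; 4.7: 43.5; 8.0: 70.8; 14: 114.3; 23: 162.3; 40: 212.2; 68: 238.5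

(readings scatter by 1 mM)

* the power of [free catalyst] that the first rate follows, about the charge of the midnight run; measure it at two percent of substrate made into product
* the power of [substrate] that the first rate follows, about the charge of the midnight run; measure it at two percent of substrate made into product (one fixed amount of product, the same in the runs compared)
* product in the dawn run at 68 min, as a share of the substrate charged

- Overall: substrate -> product, with free catalyst as catalyst.
- Constant volume, constant temperature.
- An order is taken over about fifteen percent of the charge, up and down.

I follow one substrate molecule. At each moment it can be turned by free catalyst or by product, and I read the two chances from the runs. The midnight and winter runs have the same catalyst charge, so I assume they hold the same catalyst at the same clock time. Between 23 min and 68 min, the first-order constant of the midnight run is 0.0318 /min and that of the winter run is 0.0218 /min. At 40 min the midnight run is ahead in product by 92.8 mM, so the product constant reads 0.108 /M/min.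

The early constant to 8.0 min is 0.0216 /min in the midnight run and 0.0416 /min in the noon run, which gives a catalyst power of 0.599. Scaled to the dawn charge, the catalyst constant is 0.0111 /min. Dividing it by the product constant gives 103 mM, the crossover product: the amount of product at which a substrate molecule has even chances at the fork. The dawn charge of substrate stands above that crossover, so I expect product to take over the turning in the dawn run and add no catalyst.

With the catalyst constant held steady, this is autocatalysis on an S-shaped curve, and my own reckoning gives 93.3% at 68 min. That runs high, since the winter constant stays flat while its product grows, which points to fading catalyst.

The forecast gives 0.6 in free catalyst, 0.95 in substrate and 55%, “Allowing a modest late rise”. It stands well below my figure. Watch for the upward bend in the dawn run as product passes the crossover.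

The dawn run gives 88.7% at 68 min, with powers of 0.63 in free catalyst and 1.0 in substrate.

    2 free catalyst ⇌ catalyst dimer, settled at all times (110.0 /M)
    free catalyst + substrate → product + free catalyst (3.594 /M/min)
    substrate + product → 2 product (0.1020 /M/min)
    2 free catalyst → 2 spent catalyst (2.832 /M/min)

That share is 444 mM of product, so by 68 min the dawn run stands at 4.31 times the crossover I reckoned from its starting catalyst constant. The step of substrate with product carries the gain. Taken away, the same dawn charge reaches 41.3% at 68 min.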